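All runs were generated by integration from invented constants; scatter was added.

After 5.00 h Tuesday's flask reads 12.6% of Q and Friday's, with twice the X, reads 13.6%. That gap of 1 percentage point stands against a scatter of 0.5 points on each reading, so X moves these two flasks weakly.

| flask | E | X | L | D | remark |
|---|---|---|---|---|---|
| Tuesday's | 0.020 M | 1.8 equiv | 0.5 mol% | 18 µM | the very flask that is asked about, followed so far |
| Friday's | 0.020 M | 3.6 equiv | 0.5 mol% | 18 µM | run made earlier |
| flask | 0.020 M | 1.80 equiv | 0.5 mol% | 18 µM |  |

- Tuesday's (time / h: Q / %): 0.417: 0.8; 0.833: 1.1; 2.00: 2.8; 5.00: 12.6
- Friday's (time / h: Q / %): 1.00: 1.3; 2.00: 3.2; 5.00: 13.6; 12.0: 43.0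

(readings scatter by 0.5 percentage points)

- apparent order in L when 30% of the E are converted (percent change of the rate of making Q for one percent more L charged)
- apparent order in X when 30% of the E are converted (percent change of the rate of making Q for one percent more X charged)

Neither run varies L, so two chemists argue the order in L from the charges. The first takes first order in L as the zero of the scale, the plain case of a catalyst whose whole charge works, and sets 18 µM of D beside 0.020 M of E as too small to count.

The second holds D against L instead. Tuesday's flask is charged with 100 µM of L, and if each D takes one L out for good, 82.0 µM stays working. Her number is 1.22, the poison multiplier: L charged over L left working. At a fixed conversion she lets the rate follow working L, and since D takes a fixed amount, one percent more L charged is 1.22 percent more working L. Her order in L is therefore the multiplier, and the first chemist's is one.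

The forecast takes her side, with order 1.22 in L (range 1 to 1.4) and its own caveat: “This assumes D titrates fully”. For X it gives 0.11 (range 0 to 0.3).

Tuesday's flask reaches 30% conversion after 3.32 h and gives 1.2 in L, which is the second chemist's value within the tolerance, and 0.17 in X, higher than the forecast's figure.

    E + L → L + G (k = 0.400 M⁻¹ s⁻¹)
    L + G ⇌ Z (K = 1800 M⁻¹, k = 0.532 M⁻¹ s⁻¹)
    X + Z → L + Q (k = 0.396 M⁻¹ s⁻¹)
    L + D → J (k = 179 M⁻¹ s⁻¹)

Part of the reason Tuesday's flask stands above first order in L is the path from L + D to the off-cycle form J: in the same run without that path the order falls from 1.2 to 1.0, and there the first chemist is right. By 1.20 h J already holds 18.0% of the catalyst charged, with D at 0%. The run without the path makes Q at 30% conversion 1.22 times as fast as the actual flask, against a poison multiplier of 1.22.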